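The whole route hinges on cutting the lactone O–C8 bond. In a ten-membered carbocycle that carries a cis C8–C9 epoxide, the C12 carboxyl of the acrylic acid arm on C7 is one five-membered ring (O, C12, C11, C7, C8) away from C8. Backside opening at C8 closes the cis-fused α-methylene γ-lactone, inverts C8 and leaves the epoxide oxygen as the C9 hydroxyl, so the vicinal anti O8/O9 pair and the ring fusion arise in one operation. The precursor is the 4,5:8,9-bisepoxy acid with C6 as its triethylsilyl ether; its 8,9-epoxide is laid down by iodolactonisation and base-induced reclosure, which place the oxygen on the required face.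

Key step: step 15

Remark: germacrane numbering of the target is used for all intermediates (ring C1–C10, acrylate carbons C11–C13, C14 on C10, C15 on C4); (R)-β-citronellene and but-1-en-3-yne (as a solution) are taken as commercial, and the epoxide needed is the cis (8S,9R) one, with its oxygen on the ring face opposite to the lactone oxygen of the target.

Step 1
Reactants: 1 (3R)-3,7-dimethylocta-1,6-diene [(R)-β-citronellene]
Product: 3 (4R)-4-methylhex-5-en-1-ol, via (4R)-4-methylhex-5-enal 2 (not isolated)
Conditions: O3 (1 equiv), CH2Cl2/MeOH, −78 °C; then NaBH4, −78 °C to rt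
Reagents that add atoms: ozone, O=[O+][O-]
Why: Ozonolysis with reductive work-up, in which the electron-rich trisubstituted olefin should be cleaved well before the monosubstituted vinyl group and the aldehyde is reduced in the pot; the C10 stereocentre comes from the chiral pool and is not touched.

Step 2
Reactants: 3 (4R)-4-methylhex-5-en-1-ol
Product: 4 (3R)-6-iodo-3-methylhex-1-ene
Conditions: I2, PPh3, imidazole, CH2Cl2, 0 °C
Reagents that add atoms: iodine, II
Why: Appel-type iodination of a primary alcohol under neutral conditions, with no stereocentre involved.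

Step 3
Reactants: 4 (3R)-6-iodo-3-methylhex-1-ene
Product: 5 (3R)-3-methyloct-1-en-7-yne
Conditions: LiC≡CH·H2NCH2CH2NH2, DMSO, rt
Reagents that add atoms: lithium acetylide, [Li]C#C
Why: SN2 alkylation of an acetylide by a primary iodide, which adds the two carbons that become C4 and C5.

Step 4
Reactants: 5 (3R)-3-methyloct-1-en-7-yne
Product: 7 (2E,7R)-3,7-dimethylnona-2,8-dien-1-ol, via alkenyldimethylalane 6 (not isolated)
Conditions: Me3Al, Cp2ZrCl2 (cat.), CH2Cl2, 0 °C to rt; then n-BuLi, (CH2O)n, THF, −78 °C to rt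
Reagents that add atoms: trimethylaluminium, C[Al](C)C; formaldehyde (from paraformaldehyde), C=O
Why: Negishi carboalumination adds methyl and aluminium syn across the terminal alkyne (methyl to the internal carbon), which fixes the E trisubstituted C4=C5 geometry, and the alkenylaluminate is hydroxymethylated with retention; the alkyne should react much faster than the isolated vinyl group.

Step 5
Reactants: 7 (2E,7R)-3,7-dimethylnona-2,8-dien-1-ol
Product: 8 [(2R,3R)-3-methyl-3-[(4R)-4-methylhex-5-en-1-yl]oxiran-2-yl]methanol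
Conditions: Ti(OiPr)4 (cat.), D-(−)-diethyl tartrate, t-BuOOH, 4 Å MS, CH2Cl2, −20 °C
Reagents that add atoms: tert-butyl hydroperoxide, CC(C)(C)OO
Why: Sharpless asymmetric epoxidation of the primary allylic alcohol, in which the D-(−)-tartrate ligand sets the (4R,5R) trans-epoxide by reagent control while the non-allylic vinyl group stays inert.

Step 6
Reactants: 8 [(2R,3R)-3-methyl-3-[(4R)-4-methylhex-5-en-1-yl]oxiran-2-yl]methanol
Product: 9 (2S,3R)-3-methyl-3-[(4R)-4-methylhex-5-en-1-yl]oxirane-2-carbaldehyde
Conditions: TEMPO (cat.), PhI(OAc)2, CH2Cl2, rt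
Reagents that add atoms: none
Why: Nitroxyl-catalysed oxidation of a primary alcohol, which stops at the aldehyde under nearly neutral conditions and so preserves the epoxide and the C5 configuration (the descriptor changes only through CIP priorities).

Step 7
Reactants: 10 but-1-en-3-yne
Product: 12 methyl pent-4-en-2-ynoate, via lithium but-3-en-1-yn-1-ide 11 (not isolated)
Conditions: n-BuLi, THF, −78 °C; then ClCO2Me, −78 °C to 0 °C
Reagents that add atoms: methyl chloroformate, COC(=O)Cl
Why: Deprotonation of a terminal alkyne and C-acylation of the acetylide, the standard alkynoate synthesis.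

Step 8
Reactants: 12 methyl pent-4-en-2-ynoate
Product: 14 methyl (2Z)-2-[(4,4,5,5-tetramethyl-1,3,2-dioxaborolan-2-yl)methyl]penta-2,4-dienoate, via α-aluminated dienoate 13 (not isolated)
Conditions: iBu2AlH, HMPA, THF, 0 °C; then ICH2B(pin), 0 °C to rt
Reagents that add atoms: 2-(iodomethyl)-4,4,5,5-tetramethyl-1,3,2-dioxaborolane, ICB1OC(C)(C)C(C)(C)O1
Why: Conjugate hydroalumination of the alkynoate puts hydrogen on C7 and aluminium on C11 on the same side, and alkylation of the α-aluminated ester by the iodomethylboronate with retention should give the allylboronate with the vinyl group cis to the ester, the geometry an anti allylation needs.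

Step 9
Reactants: 9 (2S,3R)-3-methyl-3-[(4R)-4-methylhex-5-en-1-yl]oxirane-2-carbaldehyde; 14 methyl (2Z)-2-[(4,4,5,5-tetramethyl-1,3,2-dioxaborolan-2-yl)methyl]penta-2,4-dienoate
Product: 16 methyl (3R,4R)-3-ethenyl-4-hydroxy-2-methylidene-4-{(2R,3R)-3-methyl-3-[(4R)-4-methylhex-5-en-1-yl]oxiran-2-yl}butanoate, via pinacol borate ester 15 (not isolated)
Conditions: toluene, 50 °C; then aq. NaHCO3
Reagents that add atoms: none
Why: Allylboration through a closed chair transition state, in which the vinyl group on C7 (trans to the CH2B carbon) sits equatorial and gives the 6,7-anti adduct, while Felkin–Anh attack anti to the C5–O bond of the epoxide should set C6 as the 5,6-erythro (6R) alcohol; the Lewis-acid-free conditions spare the epoxy aldehyde.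

Step 10
Reactants: 16 the 6-hydroxy ester from step 9
Product: 17 methyl (3R,4R)-3-ethenyl-2-methylidene-4-{(2R,3R)-3-methyl-3-[(4R)-4-methylhex-5-en-1-yl]oxiran-2-yl}-4-(triethylsilyloxy)butanoate
Conditions: TESCl, imidazole, DMAP (cat.), DMF, 0 °C to rt
Reagents that add atoms: chlorotriethylsilane, CC[Si](CC)(CC)Cl
Why: Silylation of the secondary alcohol, so that the C6 oxygen can later neither lactonise onto C12 nor guide a Lewis acid to the 4,5-epoxide.

Step 11
Reactants: 17 the C6 triethylsilyl ether from step 10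
Product: 18 methyl (4R,5R,6R,7R,8Z,10R)-4,5-epoxy-6-(triethylsilyloxy)germacra-8,11(13)-dien-12-oate (ten-membered ring with a Z C8=C9 olefin, a trans 4,5-epoxide and the methyl acrylate arm on C7)
Conditions: second-generation Hoveyda–Grubbs catalyst RuCl2(=CH-C6H4-2-OiPr)(H2IMes) (10 mol%), toluene (0.5 mM), 80 °C, argon purge
Reagents that add atoms: none
Why: Ring-closing metathesis of the two terminal vinyl groups forms C8=C9; the Z olefin is expected as the less strained geometry of a cyclodecene under equilibrating conditions, and because C4–C5 is already an epoxide no six-membered ring can form by metathesis at that position.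

Step 12
Reactants: 18 the cyclic methyl ester from step 11
Product: 19 (4R,5R,6R,7R,8Z,10R)-4,5-epoxy-6-(triethylsilyloxy)germacra-8,11(13)-dien-12-oic acid
Conditions: LiOH, THF/MeOH/H2O, rt; then AcOH to pH 5
Reagents that add atoms: lithium hydroxide, [Li+].[OH-]
Why: Saponification of the α-substituted acrylate, which the triethylsilyl ether and the epoxide should tolerate at room temperature.

Step 13
Reactants: 19 the cyclodecadienoic acid from step 12
Product: 20 (4R,5R,6R,7S,8S,9S,10R)-4,5-epoxy-9-iodo-6-(triethylsilyloxy)germacr-11(13)-en-12,8-olide (trans-fused iodolactone)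
Conditions: I2, NaHCO3, MeCN, 0 °C, dark
Reagents that add atoms: iodine, II
Why: Kinetic iodolactonisation (5-exo, anti addition): with H7 eclipsing the Z olefin to avoid allylic 1,3-strain the acrylic acid arm stands over one face of C8=C9, so the carboxylate should add to C8 on that face and iodine to C9 on the other; an oxidant directed by the C6 oxygen would be delivered to the other face, which is why the acid itself is made the delivering group.

Step 14
Reactants: 20 the trans-fused iodolactone from step 13
Product: 22 (4R,5R,6R,7S,8S,9R,10R)-4,5:8,9-diepoxy-6-(triethylsilyloxy)germacr-11(13)-en-12-oic acid, via iodohydrin carboxylate 21 (not isolated)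
Conditions: LiOH, THF/H2O, 0 °C to rt; then AcOH to pH 5, 0 °C, rapid extraction
Reagents that add atoms: lithium hydroxide, [Li+].[OH-]
Why: Base opens the lactone and the freed C8 alkoxide displaces the antiperiplanar C9 iodide (intramolecular Williamson closure, inversion at C9), giving the cis epoxide with its oxygen on the face the lactone oxygen had occupied.

Step 15
Reactants: 22 the 4,5:8,9-bisepoxy acid with C6 OTES
Product: 23 (4R,5R,6R,7S,8R,9R,10R)-4,5-epoxy-9-hydroxy-6-(triethylsilyloxy)germacr-11(13)-en-12,8-olide (cis-fused)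
Conditions: Ti(OiPr)4 (1.2 equiv), CH2Cl2, 0 °C to rt; then aq. tartaric acid
Reagents that add atoms: none
Why: Ligand exchange gives a titanium carboxylate that holds the Lewis acid beside the C8–C9 epoxide, and the carboxyl oxygen attacks C8 from the face opposite the breaking C8–O(epoxide) bond. The closest known reaction type is the acid- or Ti(OiPr)4-promoted lactonisation of γ,δ-epoxy acids to δ-hydroxy γ-lactones with inversion at the attacked carbon. The lactone ring (O, C12, C11, C7, C8) closes in the 5-exo-tet mode. C8 is set by inversion (8S to 8R) through the backside trajectory, C9 keeps the epoxide oxygen as its hydroxyl (9R), and since C7 is already fixed the cis ring fusion (H7 and H8 syn) follows. The step needs attack at C8 rather than C9 and on the 8,9- rather than the 4,5-epoxide: the five-membered transition state is favoured over the six-membered one, the tethered carboxylate reaches only the 8,9-epoxide, and the silylated C6 oxygen can neither bind titanium beside the 4,5-epoxide nor lactonise onto C12.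

Step 16
Reactants: 23 the C9 alcohol from step 15
Product: 24 (4R,5R,6R,7S,8R,9R,10R)-4,5-epoxy-9-(3-methylbut-2-enoyloxy)-6-(triethylsilyloxy)germacr-11(13)-en-12,8-olide
Conditions: 3-methylbut-2-enoyl chloride, pyridine, DMAP (cat.), CH2Cl2, 0 °C
Reagents that add atoms: 3-methylbut-2-enoyl chloride, CC(C)=CC(=O)Cl
Why: Acylation of the secondary C9 alcohol under nucleophilic catalysis, with a weak base so that the senecioyl group is not deconjugated.

Step 17
Reactants: 24 the C6 silyl ether of the target
Product: 25 (4R,5R,6R,7R,8R,9R,10R)-4,5-epoxy-6-hydroxy-9-(3-methylbut-2-enoyloxy)germacr-11(13)-en-12,8-olide (target)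
Conditions: HF·pyridine, pyridine, THF, 0 °C
Reagents that add atoms: none
Why: Fluoride cleavage of the triethylsilyl ether under pyridine-buffered, non-basic conditions, which should leave both esters, the α-methylene lactone and the epoxide intact and avoid translactonisation to C6.

Compound list
1 | (3R)-3,7-dimethylocta-1,6-diene | C=C[C@H](C)CCC=C(C)C | starting material
2 | (4R)-4-methylhex-5-enal | C=C[C@H](C)CCC=O | intermediate
3 | (4R)-4-methylhex-5-en-1-ol | C=C[C@H](C)CCCO | intermediate
4 | (3R)-6-iodo-3-methylhex-1-ene | C=C[C@H](C)CCCI | intermediate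
5 | (3R)-3-methyloct-1-en-7-yne | C=C[C@H](C)CCCC#C | intermediate
6 | dimethyl[(1E,7R)-2,7-dimethylnona-1,8-dien-1-yl]alumane | C=C[C@H](C)CCC/C(C)=C/[Al](C)C | intermediate
7 | (2E,7R)-3,7-dimethylnona-2,8-dien-1-ol | C=C[C@H](C)CCC/C(C)=C/CO | intermediate
8 | [(2R,3R)-3-methyl-3-[(4R)-4-methylhex-5-en-1-yl]oxiran-2-yl]methanol | C=C[C@H](C)CCC[C@@]1(C)O[C@@H]1CO | intermediate
9 | (2S,3R)-3-methyl-3-[(4R)-4-methylhex-5-en-1-yl]oxirane-2-carbaldehyde | C=C[C@H](C)CCC[C@@]1(C)O[C@@H]1C=O | intermediate
10 | but-1-en-3-yne | C=CC#C | starting material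
11 | lithium but-3-en-1-yn-1-ide | C=CC#C[Li] | intermediate
12 | methyl pent-4-en-2-ynoate | C=CC#CC(=O)OC | intermediate
13 | methyl (2E)-2-(diisobutylalumanyl)penta-2,4-dienoate (vinyl cis to the ester) | C=C/C=C(/[Al](CC(C)C)CC(C)C)C(=O)OC | intermediate
14 | methyl (2Z)-2-[(4,4,5,5-tetramethyl-1,3,2-dioxaborolan-2-yl)methyl]penta-2,4-dienoate | C=C/C=C(/CB1OC(C)(C)C(C)(C)O1)C(=O)OC | intermediate
15 | pinacol borate ester of 16 (O6–B) | C=C[C@H](C)CCC[C@@]1(C)O[C@@H]1[C@H](OB2OC(C)(C)C(C)(C)O2)[C@H](C=C)C(=C)C(=O)OC | intermediate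
16 | methyl (3R,4R)-3-ethenyl-4-hydroxy-2-methylidene-4-{(2R,3R)-3-methyl-3-[(4R)-4-methylhex-5-en-1-yl]oxiran-2-yl}butanoate | C=C[C@H](C)CCC[C@@]1(C)O[C@@H]1[C@H](O)[C@H](C=C)C(=C)C(=O)OC | intermediate
17 | C6 triethylsilyl ether of 16 | C=C[C@H](C)CCC[C@@]1(C)O[C@@H]1[C@H](O[Si](CC)(CC)CC)[C@H](C=C)C(=C)C(=O)OC | intermediate
18 | methyl (4R,5R,6R,7R,8Z,10R)-4,5-epoxy-6-(triethylsilyloxy)germacra-8,11(13)-dien-12-oate | C=C(C(=O)OC)[C@H]1/C=C\[C@H](C)CCC[C@@]2(C)O[C@@H]2[C@@H]1O[Si](CC)(CC)CC | intermediate
19 | (4R,5R,6R,7R,8Z,10R)-4,5-epoxy-6-(triethylsilyloxy)germacra-8,11(13)-dien-12-oic acid | C=C(C(=O)O)[C@H]1/C=C\[C@H](C)CCC[C@@]2(C)O[C@@H]2[C@@H]1O[Si](CC)(CC)CC | intermediate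
20 | (4R,5R,6R,7S,8S,9S,10R)-4,5-epoxy-9-iodo-6-(triethylsilyloxy)germacr-11(13)-en-12,8-olide, trans-fused | C=C1C(=O)O[C@@H]2[C@@H](I)[C@H](C)CCC[C@@]3(C)O[C@@H]3[C@H](O[Si](CC)(CC)CC)[C@@H]12 | intermediate
21 | lithium (4R,5R,6R,7S,8S,9S,10R)-4,5-epoxy-8-hydroxy-9-iodo-6-(triethylsilyloxy)germacr-11(13)-en-12-oate | C=C(C(=O)[O-])[C@H]1[C@H](O)[C@@H](I)[C@H](C)CCC[C@@]2(C)O[C@@H]2[C@@H]1O[Si](CC)(CC)CC.[Li+] | intermediate
22 | (4R,5R,6R,7S,8S,9R,10R)-4,5:8,9-diepoxy-6-(triethylsilyloxy)germacr-11(13)-en-12-oic acid | C=C(C(=O)O)[C@H]1[C@@H]2O[C@@H]2[C@H](C)CCC[C@@]3(C)O[C@@H]3[C@@H]1O[Si](CC)(CC)CC | intermediate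
23 | (4R,5R,6R,7S,8R,9R,10R)-4,5-epoxy-9-hydroxy-6-(triethylsilyloxy)germacr-11(13)-en-12,8-olide, cis-fused | C=C1C(=O)O[C@H]2[C@H](O)[C@H](C)CCC[C@@]3(C)O[C@@H]3[C@H](O[Si](CC)(CC)CC)[C@@H]12 | intermediate
24 | (4R,5R,6R,7S,8R,9R,10R)-4,5-epoxy-9-(3-methylbut-2-enoyloxy)-6-(triethylsilyloxy)germacr-11(13)-en-12,8-olide | C=C1C(=O)O[C@H]2[C@H](OC(=O)C=C(C)C)[C@H](C)CCC[C@@]3(C)O[C@@H]3[C@H](O[Si](CC)(CC)CC)[C@@H]12 | intermediate
25 | (4R,5R,6R,7R,8R,9R,10R)-4,5-epoxy-6-hydroxy-9-(3-methylbut-2-enoyloxy)germacr-11(13)-en-12,8-olide | C=C1C(=O)O[C@H]2[C@H](OC(=O)C=C(C)C)[C@H](C)CCC[C@@]3(C)O[C@@H]3[C@H](O)[C@@H]12 | target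

Total step count: 17 steps.
Longest linear sequence: 15 steps (steps 1–6 and 9–17 from 1); steps 7 and 8 prepare boronate 14 from 10.

Steps most likely to fail

Step 15. The closure may be slow because the carboxyl oxygen is a weak nucleophile and must reach C8 through a strained, nearly eclipsed C6–C7–C8–C9 arrangement. Prolonged exposure to the Lewis acid could then start ionisation of the trisubstituted 4,5-epoxide. The fallback sets out from acid 22, which would be coupled with dimethylamine (EDC·HCl, HOBt, Me2NH·HCl, iPr2NEt, CH2Cl2, 0 °C) to the epoxy N,N-dimethylamide F1. The amide oxygen is a far better neutral nucleophile and should open the 8,9-epoxide at C8 with inversion under PPTS in wet CH2Cl2, via a cyclic iminium ether that water hydrolyses in the same pot. This returns to the route at hydroxy lactone 23.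

Step 11. Closing a ten-membered ring between two branched vinyl groups may lose out to intermolecular metathesis and oligomerisation. The fallback sets out from 9 and 14: the allylboration mixture is heated on (toluene, 110 °C) so that borate 15 lactonises to the trans α-methylene-γ-butyrolactone diene F2, whose ring holds the C7 vinyl group and the C5 side chain as in a trans-fused germacranolide. Ring-closing metathesis with the same ruthenium catalyst should then give the bicyclic 6,12-olide F3. LiOH in THF/H2O opens the lactone to the hydroxy acid F4 (kept as its lithium salt), TESCl and imidazole give the bis(triethylsilyl) derivative F5, and K2CO3 in MeOH/H2O cleaves only the silyl ester. This returns to the route at acid 19.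

Step 9. Facial discrimination of the epoxy aldehyde may be poor, so that the anti-Felkin 6-epimeric series forms alongside, or the uncatalysed addition may be so slow that the aldehyde degrades. The fallback sets out from allylic alcohol 7, oxidised with MnO2 (CH2Cl2, rt) to the enal F6. Thermal allylboration with 14 would give the 6,7-anti dienol F7, as a mixture with its 6,7-bis-epimer since the enal has no nearby stereocentre. Epoxidation with Ti(OiPr)4, D-(−)-diisopropyl tartrate and a sub-stoichiometric amount of t-BuOOH under kinetic-resolution conditions should convert only the diastereomer with the C6 configuration of 16 into the erythro epoxy alcohol and leave the other behind. This returns to the route at 16.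

Further compounds
F1 | step 15 | (4R,5R,6R,7S,8S,9R,10R)-4,5:8,9-diepoxy-N,N-dimethyl-6-(triethylsilyloxy)germacr-11(13)-en-12-amide | C=C(C(=O)N(C)C)[C@H]1[C@@H]2O[C@@H]2[C@H](C)CCC[C@@]3(C)O[C@@H]3[C@@H]1O[Si](CC)(CC)CC
F2 | step 11 | (4R,5R)-4-ethenyl-3-methylidene-5-{(2R,3R)-3-methyl-3-[(4R)-4-methylhex-5-en-1-yl]oxiran-2-yl}oxolan-2-one | C=C[C@H](C)CCC[C@@]1(C)O[C@@H]1[C@@H]2OC(=O)C(=C)[C@H]2C=C
F3 | step 11 | (4R,5R,6R,7R,8Z,10R)-4,5-epoxygermacra-8,11(13)-dien-12,6-olide, trans-fused | C=C1C(=O)O[C@@H]2[C@@H]1/C=C\[C@H](C)CCC[C@@]3(C)O[C@@H]32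
F4 | step 11 | (4R,5R,6R,7R,8Z,10R)-4,5-epoxy-6-hydroxygermacra-8,11(13)-dien-12-oic acid | C=C(C(=O)O)[C@H]1/C=C\[C@H](C)CCC[C@@]2(C)O[C@@H]2[C@@H]1O
F5 | step 11 | triethylsilyl (4R,5R,6R,7R,8Z,10R)-4,5-epoxy-6-(triethylsilyloxy)germacra-8,11(13)-dien-12-oate | C=C(C(=O)O[Si](CC)(CC)CC)[C@H]1/C=C\[C@H](C)CCC[C@@]2(C)O[C@@H]2[C@@H]1O[Si](CC)(CC)CC
F6 | step 9 | (2E,7R)-3,7-dimethylnona-2,8-dienal | C=C[C@H](C)CCC/C(C)=C/C=O
F7 | step 9 | methyl (3R,4S,5E,10R)-3-ethenyl-4-hydroxy-6,10-dimethyl-2-methylidenedodeca-5,11-dienoate | C=C[C@H](C)CCC/C(C)=C/[C@H](O)[C@H](C=C)C(=C)C(=O)OC
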